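Retrosynthetic overview
1. Numbering used for every compound (clerodane type): ring A = C1, C2 (ketone), C3, C4, C5, C10; ring B = C5, C6 (OAc), C7, C8, C9, C10; ring C = C1, C2, C3, C20, C9, C10 (C20 is the CH2 tying C9 to C3); methyls C17 on C8, C18 on C4, C19 on C5; side chain C11–C16 on C9.
2. Enabling feature: the C6 oxygen and the C2 ketone are 1,5-related through C5–C4–C3, so C5 is the enolate carbon of a C6 ketone, C4 is the β-carbon of a C2 enone (C3=C4), and the C3 enolate left by the addition stands three atoms from C20.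
3. Key disconnection: C4–C5 (intramolecular Michael addition, closes ring A) and, in the same operation, C3–C20 (enolate alkylation, closes ring C), from a monocyclic ring-B ketone carrying an (E)-2-oxopent-3-enyl arm on C10 and CH2OTf on C9.
4. Before that: C1–C10 by Michael addition of a β-keto ester tethered through the C20 oxygen (fixes C10; tether carbon later lost as CO2); ring B with C8 and C9 by a catalytic enantioselective Diels–Alder reaction of a 2-silyloxydiene with an (E)-2-alkylbut-2-enal.
5. After that: C6 ketone to the equatorial acetate, and the (E)-trisubstituted side-chain alkene to the (13S)-vinyl carbinol by asymmetric epoxidation and selenoxide elimination. Ring order: B, then A and C together.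

Key step: step 14

Remark on the chemistry: the (S)-oxazaborolidinium salt of the Diels–Alder step is assumed to leave the Re face of C9 of the bound enal open (formyl C–H···O binding model); if the sense is the reverse, the (R)-catalyst is used and nothing else changes.

Step 1
Reactants: 1 (E)-2-methylbut-2-enal (tiglic aldehyde)
Product: 2 (E)-3-methylpenta-1,3-diene
Conditions: Ph3PCH3Br, KOtBu, THF, 0 → 23 °C; codistilled and used as THF solution
Reagents that add atoms: methyltriphenylphosphonium bromide, C[P+](c1ccccc1)(c1ccccc1)c1ccccc1.[Br-]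
Why: Wittig methylenation of the aldehyde; the trisubstituted (E)-double bond is a spectator, so its geometry is carried over.

Step 2
Reactants: 2 (E)-3-methylpenta-1,3-diene
Product: 4 (E)-3-methylpent-3-en-1-ol, via alkylborane 3 (not isolated)
Conditions: 9-BBN, THF, 0 → 23 °C; then NaOH, H2O2, H2O, 0 → 23 °C
Reagents that add atoms: hydrogen peroxide, OO
Why: Hydroboration–oxidation; 9-BBN should add only to the monosubstituted vinyl group with boron on the terminal carbon, the trisubstituted alkene being too hindered.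

Step 3
Reactants: 4 (E)-3-methylpent-3-en-1-ol
Product: 5 (E)-5-iodo-3-methylpent-2-ene
Conditions: PPh3, I2, imidazole, CH2Cl2, 0 → 23 °C
Reagents that add atoms: iodine, II
Why: Appel iodination of a primary alcohol (SN2 on the alkoxyphosphonium ion); the alkene is not involved.

Step 4
Reactants: 6 (E)-but-2-enal (crotonaldehyde); 7 tert-butylamine
Product: 8 (1E,2E)-N-tert-butylbut-2-en-1-imine
Conditions: MgSO4, Et2O, 0 → 23 °C; distillation
Reagents that add atoms: none
Why: Imine condensation; the bulky N-substituent gives the (E)-imine and later steers alkylation to carbon.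

Step 5
Reactants: 8 (1E,2E)-N-tert-butylbut-2-en-1-imine; 5 (E)-5-iodo-3-methylpent-2-ene
Product: 11 (2E,5E)-2-ethylidene-5-methylhept-5-enal, via alkylated imine 9 (not isolated), via deconjugated aldehyde 10 (not isolated)
Conditions: LiN(iPr)2, THF/DMPU, −78 °C; 5, −78 → 0 °C; aq. oxalic acid, 23 °C; DBU (0.1 equiv), CH2Cl2, 23 °C
Reagents that add atoms: water, O
Why: α-Alkylation of the lithiated 1-azadiene (metalloenamine alkylation), hydrolysis of the imine by the aqueous acid (water supplies the aldehyde oxygen and tert-butylamine is released) and base-mediated isomerization into conjugation should give the more stable (E)-2-alkylbut-2-enal, with CHO trans to the β-methyl.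

Step 6
Reactants: 12 3-methylbut-3-en-2-one
Product: 13 2-methyl-3-(triisopropylsilyloxy)buta-1,3-diene
Conditions: TIPSOTf, Et3N, Et2O, 0 °C
Reagents that add atoms: triisopropylsilyl trifluoromethanesulfonate, CC(C)[Si](OS(=O)(=O)C(F)(F)F)(C(C)C)C(C)C
Why: Soft enolization and O-silylation of the methyl ketone give the cross-conjugated 2-silyloxydiene; only the acetyl methyl can enolize.

Step 7
Reactants: 11 (2E,5E)-2-ethylidene-5-methylhept-5-enal; 13 2-methyl-3-(triisopropylsilyloxy)buta-1,3-diene
Product: 14 (1R,6R)-3,6-dimethyl-1-[(E)-3-methylpent-3-enyl]-4-(triisopropylsilyloxy)cyclohex-3-ene-1-carbaldehyde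
Conditions: (S)-3,3-diphenyl-1-(o-tolyl)tetrahydro-1H,3H-pyrrolo[1,2-c][1,3,2]oxazaborole (0.2 equiv), Tf2NH (0.18 equiv), CH2Cl2, −78 → −40 °C
Reagents that add atoms: none
Why: Catalytic enantioselective Diels–Alder reaction: the silyloxy group steers the nucleophilic C7 terminus of the diene to C8 (β-carbon), suprafacial addition carries the (E)-geometry of 11 into the cis relationship of C17 and the C11 chain, and attack on the C9 Re face of the catalyst-bound s-trans enal should fix C8 and C9 in the absolute sense.

Step 8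
Reactants: 14 Diels–Alder aldehyde
Product: 15 [(1R,6R)-3,6-dimethyl-1-[(E)-3-methylpent-3-enyl]-4-(triisopropylsilyloxy)cyclohex-3-en-1-yl]methanol
Conditions: NaBH4, MeOH/CH2Cl2, −40 → 0 °C
Reagents that add atoms: none
Why: Chemoselective hydride reduction of the aldehyde; the ring ketone is masked as its silyl enol ether and no stereocentre is touched.

Step 9
Reactants: 15 silyl enol ether alcohol
Product: 16 (4S,5R)-4-(hydroxymethyl)-2,5-dimethyl-4-[(E)-3-methylpent-3-enyl]cyclohex-2-en-1-one
Conditions: Pd(OAc)2 (1.2 equiv), MeCN, 40 °C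
Reagents that add atoms: none
Why: Saegusa–Ito oxidation: the divalent palladium enolate from the tetrasubstituted silyl enol ether should lose the ring hydrogen at C10 by β-hydride elimination, giving the C5=C10 enone regiospecifically without touching C8 and C9.

Step 10
Reactants: 17 2,2-dimethyl-1,3-dioxane-4,6-dione; 18 (E)-but-2-enoyl chloride
Product: 19 5-[(E)-1-hydroxybut-2-enylidene]-2,2-dimethyl-1,3-dioxane-4,6-dione
Conditions: pyridine, CH2Cl2, 0 → 23 °C
Reagents that add atoms: none
Why: C-acylation of the cyclic malonate; the enolized acyl derivative is a thermal acylketene precursor.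

Step 11
Reactants: 16 ring-B enone alcohol; 19 acylated dioxanedione
Product: 21 (4aS,8R,8aS)-4-[(E)-but-2-enoyl]-5,8-dimethyl-8a-[(E)-3-methylpent-3-enyl]-4a,5,8,8a-tetrahydro-1H-isochromene-3,6(4H,7H)-dione, via β-keto ester 20 (not isolated)
Conditions: PhMe, 90 °C; then Cs2CO3 (0.3 equiv), MeCN (0.01 M), 23 °C; AcOH quench
Reagents that add atoms: none
Why: Thermolysis of 19 gives an acylketene that acylates the neopentyl alcohol, and the β-keto ester enolate then adds 6-exo-trig to C10 of the enone (intramolecular Michael addition); the short tether delivers the nucleophile axially to the C10 face on the side of C20 (cis-fused lactone), which sets C10, and the acidic β-keto lactone holds the charge so the sequence stops here.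

Step 12
Reactants: 21 β-keto δ-lactone
Product: 23 (3R,4S,5R)-4-(hydroxymethyl)-2,5-dimethyl-4-[(E)-3-methylpent-3-enyl]-3-[(E)-2-oxopent-3-enyl]cyclohexan-1-one, via β-keto acid 22 (not isolated)
Conditions: H2O (10 equiv), DMSO, 120 °C
Reagents that add atoms: none
Why: Neutral thermal hydrolysis and decarboxylation of the β-keto lactone removes the tether carbon as CO2, frees the C20 alcohol and leaves the enone and the C8, C9, C10 centres untouched.

Step 13
Reactants: 23 hydroxy enone diketone
Product: 24 (3R,4S,5R)-2,5-dimethyl-4-[(E)-3-methylpent-3-enyl]-3-[(E)-2-oxopent-3-enyl]-4-[(trifluoromethylsulfonyloxy)methyl]cyclohexan-1-one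
Conditions: Tf2O, pyridine, CH2Cl2, −78 → −30 °C
Reagents that add atoms: trifluoromethanesulfonic anhydride, O=S(=O)(OS(=O)(=O)C(F)(F)F)C(F)(F)F
Why: Sulfonylation of the primary neopentyl alcohol at low temperature; the ketones do not react and the neopentyl triflate has no β-hydrogen to eliminate.

Step 14
Reactants: 24 ring-B ketone with enone arm and C20 triflate
Product: 26 (3R,4R,5S,8R,9S,10S)-3,20-cycloclerod-13(E)-ene-2,6-dione, via bicyclic potassium enolate 25 (not isolated)
Conditions: KOtBu (1.3 equiv), 18-crown-6, THF/t-BuOH (10:1, 0.01 M), −40 → 23 °C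
Reagents that add atoms: none
Why: KOtBu sets up equilibrating enolates of 24; the C5 enolate of the C6 ketone undergoes a 6-endo-trig intramolecular Michael addition to C4 of the (E)-enone that closes ring A and leaves the C3 enolate, which then displaces the neopentyl triflate at C20 in a 6-exo-tet alkylation that closes ring C (the bicyclo[2.2.2]octanone). The closest known reaction type is the Michael-initiated ring closure (intramolecular conjugate addition followed by intramolecular enolate alkylation) used for bicyclo[2.2.2]octanones. C5 is set by the tether: the arm delivers C4 to the enolate face cis to C1, which is also the face of C20, so the A/B fusion is cis with C19 cis to H10, and any trans-fused adduct cannot reach C20 and should revert by retro-Michael reaction. C4 is set by the (E)-enone geometry in an open, crown-ether-separated transition state with the enone carbonyl turned away from the enolate oxygen, which should place C18 syn to C19; C3 follows from the cage. The step needs regioselection among the enolizable positions and C- over O-alkylation, and the substrate secures both, because the C1 and C7 enolates could close only four-membered rings and O-alkylation would give a bridgehead enol ether, so these enolates merely equilibrate. The alkylation is irreversible and should pull all material through.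

Step 15
Reactants: 26 tricyclic 2,6-diketone
Product: 29 (3R,4R,5S,6R,8R,9S,10S)-6-hydroxy-3,20-cycloclerod-13(E)-en-2-one, via dimethyl ketal 27 (not isolated), via ketal alcohol 28 (not isolated)
Conditions: CeCl3·7H2O, HC(OMe)3, MeOH, 23 °C; then NaBH4, −40 → 0 °C; then 1 M HCl, THF, 23 °C
Reagents that add atoms: none
Why: Luche-type in situ protection: lanthanide-catalysed ketalization should occur only at the less hindered C2 ketone, NaBH4 then reduces the free α-quaternary C6 ketone, where the equatorial approach is blocked by the axial C4–C5 cage bond on C5 so that hydride should enter axially and give the equatorial (6R)-alcohol, and the acid work-up returns the C2 ketone.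

Step 16
Reactants: 29 keto alcohol
Product: 30 (3R,4R,5S,6R,8R,9S,10S)-6-acetoxy-3,20-cycloclerod-13(E)-en-2-one
Conditions: Ac2O, Et3N, DMAP (cat.), CH2Cl2, 23 °C
Reagents that add atoms: acetic anhydride, CC(=O)OC(C)=O
Why: DMAP-catalysed acylation of the hindered secondary alcohol; no stereocentre is touched.

Step 17
Reactants: 30 keto acetate
Product: 31 (13S,14S)-13,14-epoxide of 30
Conditions: 1,2:4,5-di-O-isopropylidene-β-L-erythro-2,3-hexodiulo-2,6-pyranose (L-fructose-derived ketone, 0.3 equiv), KHSO5 (Oxone triple salt), K2CO3, Bu4NHSO4, MeCN/dimethoxymethane/aq. buffer (pH 10.5), 0 °C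
Reagents that add atoms: potassium peroxymonosulfate, [K+].[O-]S(=O)(=O)OO
Why: Shi epoxidation: the chiral dioxirane should deliver oxygen to one face of the only alkene through the spiro transition state (reagent control, remote from the core), the L-fructose-derived ketone giving the (13S,14S)-epoxide; the buffered medium at 0 °C should spare the hindered acetate.

Step 18
Reactants: 31 (13S,14S)-epoxide
Product: 34 (3R,4R,5S,6R,8R,9S,10S,13S)-6-acetoxy-13-hydroxy-3,20-cycloclerod-14-en-2-one (target), via hydroxy selenide 32 (not isolated), via selenoxide 33 (not isolated)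
Conditions: (PhSe)2, NaBH4, EtOH, 23 °C, then AcOH; 31, 60 °C; then 30% H2O2, pyridine, THF, 0 → 40 °C
Reagents that add atoms: none
Why: Selenolate opens the epoxide at the less substituted C14 (SN2), and selenoxide syn-elimination can take a hydrogen only from the C15 methyl, so the C14=C15 vinyl group appears while the C13 carbinol centre keeps its configuration.

Compound list
1 | (E)-2-methylbut-2-enal (tiglic aldehyde) | C/C=C(\C)C=O | starting material
2 | (E)-3-methylpenta-1,3-diene | C=C/C(C)=C/C | intermediate
3 | 9-[(E)-3-methylpent-3-enyl]-9-borabicyclo[3.3.1]nonane | C/C=C(\C)CCB1C2CCCC1CCC2 | intermediate (not isolated)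
4 | (E)-3-methylpent-3-en-1-ol | C/C=C(\C)CCO | intermediate
5 | (E)-5-iodo-3-methylpent-2-ene | C/C=C(\C)CCI | intermediate
6 | (E)-but-2-enal (crotonaldehyde) | C/C=C/C=O | starting material
7 | tert-butylamine | CC(C)(C)N | starting material
8 | (1E,2E)-N-tert-butylbut-2-en-1-imine | C/C=C/C=N/C(C)(C)C | intermediate
9 | N-tert-butyl imine of racemic 2-[(E)-3-methylpent-3-enyl]but-3-enal | C=CC(CC/C(C)=C/C)/C=N/C(C)(C)C | intermediate (not isolated)
10 | racemic 2-[(E)-3-methylpent-3-enyl]but-3-enal | C=CC(CC/C(C)=C/C)C=O | intermediate (not isolated)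
11 | (2E,5E)-2-ethylidene-5-methylhept-5-enal | C/C=C(/C=O)CC/C(C)=C/C | intermediate
12 | 3-methylbut-3-en-2-one | CC(=O)C(C)=C | starting material
13 | 2-methyl-3-(triisopropylsilyloxy)buta-1,3-diene | C=C(C)C(=C)O[Si](C(C)C)(C(C)C)C(C)C | intermediate
14 | (1R,6R)-3,6-dimethyl-1-[(E)-3-methylpent-3-enyl]-4-(triisopropylsilyloxy)cyclohex-3-ene-1-carbaldehyde | C/C=C(\C)CC[C@@]1(C=O)CC(C)=C(O[Si](C(C)C)(C(C)C)C(C)C)C[C@H]1C | intermediate
15 | [(1R,6R)-3,6-dimethyl-1-[(E)-3-methylpent-3-enyl]-4-(triisopropylsilyloxy)cyclohex-3-en-1-yl]methanol | C/C=C(\C)CC[C@@]1(CO)CC(C)=C(O[Si](C(C)C)(C(C)C)C(C)C)C[C@H]1C | intermediate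
16 | (4S,5R)-4-(hydroxymethyl)-2,5-dimethyl-4-[(E)-3-methylpent-3-enyl]cyclohex-2-en-1-one | C/C=C(\C)CC[C@@]1(CO)C=C(C)C(=O)C[C@H]1C | intermediate
17 | 2,2-dimethyl-1,3-dioxane-4,6-dione | CC1(C)OC(=O)CC(=O)O1 | starting material
18 | (E)-but-2-enoyl chloride | C/C=C/C(=O)Cl | starting material
19 | 5-[(E)-1-hydroxybut-2-enylidene]-2,2-dimethyl-1,3-dioxane-4,6-dione | C/C=C/C(O)=C1C(=O)OC(C)(C)OC1=O | intermediate
20 | [(1S,6R)-3,6-dimethyl-1-[(E)-3-methylpent-3-enyl]-4-oxocyclohex-2-en-1-yl]methyl (E)-3-oxohex-4-enoate | C/C=C(\C)CC[C@@]1(COC(=O)CC(=O)/C=C/C)C=C(C)C(=O)C[C@H]1C | intermediate (not isolated)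
21 | (4aS,8R,8aS)-4-[(E)-but-2-enoyl]-5,8-dimethyl-8a-[(E)-3-methylpent-3-enyl]-4a,5,8,8a-tetrahydro-1H-isochromene-3,6(4H,7H)-dione (β-keto δ-lactone C20–O–CO–C1 with C1 bonded to C10; C1 and C5 as epimer mixtures) | C/C=C(\C)CC[C@@]12COC(=O)C(C(=O)/C=C/C)[C@@H]1C(C)C(=O)C[C@H]2C | intermediate
22 | β-keto acid from ring opening of 21 (C1 carries CO2H and the (E)-but-2-enoyl group; C20 alcohol free; other centres as in 21) | C/C=C(\C)CC[C@@]1(CO)[C@H](C(C(=O)O)C(=O)/C=C/C)C(C)C(=O)C[C@H]1C | intermediate (not isolated)
23 | (3R,4S,5R)-4-(hydroxymethyl)-2,5-dimethyl-4-[(E)-3-methylpent-3-enyl]-3-[(E)-2-oxopent-3-enyl]cyclohexan-1-one (C2 epimer mixture) | C/C=C(\C)CC[C@@]1(CO)[C@H](CC(=O)/C=C/C)C(C)C(=O)C[C@H]1C | intermediate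
24 | (3R,4S,5R)-2,5-dimethyl-4-[(E)-3-methylpent-3-enyl]-3-[(E)-2-oxopent-3-enyl]-4-[(trifluoromethylsulfonyloxy)methyl]cyclohexan-1-one (C2 epimer mixture) | C/C=C(\C)CC[C@@]1(COS(=O)(=O)C(F)(F)F)[C@H](CC(=O)/C=C/C)C(C)C(=O)C[C@H]1C | intermediate
25 | potassium C2(3)-enolate of the cis-fused ring A/B 2,6-diketone bearing the C20 triflate (C4, C5, C8, C9, C10 as in 26) | C/C=C(\C)CC[C@@]1(COS(=O)(=O)C(F)(F)F)[C@@H]2CC([O-])=C[C@@H](C)[C@]2(C)C(=O)C[C@H]1C.[K+] | intermediate (not isolated)
26 | (3R,4R,5S,8R,9S,10S)-3,20-cycloclerod-13(E)-ene-2,6-dione | C/C=C(\C)CC[C@@]12C[C@H]3C(=O)C[C@@H]1[C@](C)([C@@H]3C)C(=O)C[C@H]2C | intermediate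
27 | 2,2-dimethyl ketal of 26 (C6 ketone free) | C/C=C(\C)CC[C@@]12C[C@H]3C(OC)(OC)C[C@@H]1[C@](C)([C@@H]3C)C(=O)C[C@H]2C | intermediate (not isolated)
28 | (6R)-6-hydroxy 2,2-dimethyl ketal | C/C=C(\C)CC[C@@]12C[C@H]3C(OC)(OC)C[C@@H]1[C@](C)([C@@H]3C)[C@H](O)C[C@H]2C | intermediate (not isolated)
29 | (3R,4R,5S,6R,8R,9S,10S)-6-hydroxy-3,20-cycloclerod-13(E)-en-2-one | C/C=C(\C)CC[C@@]12C[C@H]3C(=O)C[C@@H]1[C@](C)([C@@H]3C)[C@H](O)C[C@H]2C | intermediate
30 | (3R,4R,5S,6R,8R,9S,10S)-6-acetoxy-3,20-cycloclerod-13(E)-en-2-one | C/C=C(\C)CC[C@@]12C[C@H]3C(=O)C[C@@H]1[C@](C)([C@@H]3C)[C@H](OC(C)=O)C[C@H]2C | intermediate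
31 | (3R,4R,5S,6R,8R,9S,10S,13S,14S)-6-acetoxy-13,14-epoxy-3,20-cycloclerodan-2-one | C[C@@H]1O[C@@]1(C)CC[C@@]23C[C@H]4C(=O)C[C@@H]2[C@](C)([C@@H]4C)[C@H](OC(C)=O)C[C@H]3C | intermediate
32 | (13S)-13-hydroxy-14-(phenylselanyl) derivative of 30 (C14 inverted relative to 31) | C[C@@H]([Se]c1ccccc1)[C@@](C)(O)CC[C@@]23C[C@H]4C(=O)C[C@@H]2[C@](C)([C@@H]4C)[C@H](OC(C)=O)C[C@H]3C | intermediate (not isolated)
33 | selenoxide of 32 | C[C@@H]([Se](=O)c1ccccc1)[C@@](C)(O)CC[C@@]23C[C@H]4C(=O)C[C@@H]2[C@](C)([C@@H]4C)[C@H](OC(C)=O)C[C@H]3C | intermediate (not isolated)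
34 | (3R,4R,5S,6R,8R,9S,10S,13S)-6-acetoxy-13-hydroxy-3,20-cycloclerod-14-en-2-one (CNP0281208.1) | C=C[C@@](C)(O)CC[C@@]12C[C@H]3C(=O)C[C@@H]1[C@](C)([C@@H]3C)[C@H](OC(C)=O)C[C@H]2C | target

Total step count: 18
Longest linear sequence: 15 steps (steps 1, 2, 3, 5, 7, 8, 9, 11, 12, 13, 14, 15, 16, 17, 18)

Steps most likely to fail

Step 14. Displacement of the neopentyl triflate by the C3 enolate may be too slow, so that S–O cleavage of the triflate or Grob-type fragmentation of ring B overtakes ring closure. γ-Deprotonation of the enone at C18 may also let the extended dienolate alkylate at C3 before the Michael addition has taken place, and a chelated transition state may erode facial control at C4. The fallback sets out from 23. Oxidation (SO3·pyridine, DMSO, iPr2NEt) should give the C20 aldehyde F1. K2CO3 in MeOH should then run the same Michael addition and trap the C3 enolate by intramolecular aldol addition to the non-enolizable aldehyde, giving the tricyclic aldol F2. Acylation with 1,1'-thiocarbonyldiimidazole should give the thiocarbonylimidazolide F3. Bu3SnH/AIBN at high stannane concentration (Barton–McCombie deoxygenation, so that hydrogen transfer outruns cyclization of the C20 radical onto the side-chain alkene) should return to the route at 26.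

Step 7. The α,β-disubstituted enal may react sluggishly with the chiral Lewis acid, Mukaiyama aldol addition at the formyl group may compete, and enantiofacial discrimination may be incomplete. The fallback sets out from 11 and 13. An Et2AlCl-promoted Diels–Alder reaction without chiral catalyst should give the racemate, that is 14 together with its mirror image, the ent-aldehyde F4. NaBH4 should give 15 together with the ent-alcohol F5. Esterification with (S)-2-methoxy-2-phenylacetic acid (DCC, DMAP) should give the diastereomeric esters, the mandelate F6 (from 15) and the mandelate F7 (from F5), which are separated by chromatography. K2CO3/MeOH on F6 should return to the route at 15.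

Step 15. Discrimination of the two ketones in the in situ ketalization may be incomplete (over-reduction at C2). The axial approach to C6 passes the syn-axial C17 methyl, so hydride delivery at C6 may show poor facial selectivity. The fallback sets out from 26. (TMSOCH2)2 with catalytic TMSOTf at −78 °C should protect only the less hindered C2 ketone as the dioxolane F8. Li in NH3/THF with t-BuOH should reduce the C6 ketone under thermodynamic control to the equatorial alcohol, the ketal alcohol F9; the axial epimer would be syn-diaxial to C17 and is disfavoured. PPTS in wet acetone should return to the route at 29.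

Further compounds
F1 | step 14 | (3R,4S,5R)-4-formyl analogue of 23 (C20 aldehyde) | C/C=C(\C)CC[C@@]1(C=O)[C@H](CC(=O)/C=C/C)C(C)C(=O)C[C@H]1C
F2 | step 14 | 20-hydroxy derivative of 26 (tricyclic aldol, C20 epimer mixture) | C/C=C(\C)CC[C@@]12C(O)[C@H]3C(=O)C[C@@H]1[C@](C)([C@@H]3C)C(=O)C[C@H]2C
F3 | step 14 | O-(imidazol-1-ylthiocarbonyl) derivative of F2 | C/C=C(\C)CC[C@@]12C(OC(=S)n3ccnc3)[C@H]4C(=O)C[C@@H]1[C@](C)([C@@H]4C)C(=O)C[C@H]2C
F4 | step 7 | (1S,6S)-enantiomer of aldehyde 14 | C/C=C(\C)CC[C@]1(C=O)CC(C)=C(O[Si](C(C)C)(C(C)C)C(C)C)C[C@@H]1C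
F5 | step 7 | (1S,6S)-enantiomer of alcohol 15 | C/C=C(\C)CC[C@]1(CO)CC(C)=C(O[Si](C(C)C)(C(C)C)C(C)C)C[C@@H]1C
F6 | step 7 | (S)-2-methoxy-2-phenylacetate of 15 | C/C=C(\C)CC[C@@]1(COC(=O)[C@@H](OC)c2ccccc2)CC(C)=C(O[Si](C(C)C)(C(C)C)C(C)C)C[C@H]1C
F7 | step 7 | (S)-2-methoxy-2-phenylacetate of F5 | C/C=C(\C)CC[C@]1(COC(=O)[C@@H](OC)c2ccccc2)CC(C)=C(O[Si](C(C)C)(C(C)C)C(C)C)C[C@@H]1C
F8 | step 15 | 2,2-ethylenedioxy ketal of 26 | C/C=C(\C)CC[C@@]12C[C@H]3C4(OCCO4)C[C@@H]1[C@](C)([C@@H]3C)C(=O)C[C@H]2C
F9 | step 15 | (6R)-6-hydroxy 2,2-ethylenedioxy ketal | C/C=C(\C)CC[C@@]12C[C@H]3C4(OCCO4)C[C@@H]1[C@](C)([C@@H]3C)[C@H](O)C[C@H]2C
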